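## The problem

Compound 10 is an 8-O-4' neolignan with an open three-carbon chain: the benzylic carbon C7 carries ring A (3,4,5-trimethoxyphenyl) and a free hydroxyl, C8 is bound through oxygen to ring B (4-allyl-2,6-dimethoxyphenyl), and C9 is a primary alcohol. No ring has to be built and both arenes can be bought fully substituted, so the work lies in one carbon–carbon bond, one hindered secondary alkyl aryl ether whose oxygen sits between two ortho-methoxy groups, and two adjacent stereocentres. Both centres are R, which is the threo arrangement of the C7 hydroxyl and the C8 aryloxy group. C8 can be taken from the chiral pool and, lying next to C7, can direct the creation of C7 by 1,2-induction; the reverse order would demand a substitution next to an easily ionised benzylic position. Three features need care: the terminal allyl group (it migrates into conjugation under strong base or with transition-metal hydrides and rules out hydrogenolysis), the benzylic alcohol on the very electron-rich ring A (it ionises in acid and would scramble C7), and any C7 carbonyl precursor, whose C8 hydrogen is acidic. The enabling feature is the C8 ether oxygen, flanked by the ortho-methoxy oxygens of ring B: when C7 is an aldehyde carbon, magnesium can bind this oxygen and the carbonyl oxygen in a five-membered chelate, so that an aryl nucleophile carrying ring A arrives on the face that gives the threo alcohol. The C9 oxygen must be masked by a group too bulky to compete for the metal.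

## Retrosynthesis

**10 to 9.** The O–Si bond of a C9 silyl ether is cut. The primary alcohol has to be masked during the organometallic step, and the triisopropylsilyl ether of 9 is removed at the end by fluoride without acid, which the benzylic alcohol would not tolerate. The forward reaction only has to cleave Si–O and leave everything else alone.

**9 to 8 and 7.** The bond between ring A and C7 is cut, giving the α-aryloxy aldehyde 8 and the arylmagnesium bromide 7. The neighbouring C7–C8 cut, an aldol construction, would have to set two centres at once under external control. A late C8–O cut would pit the hindered phenol 4 against a secondary carbon next to an ionisable benzylic position. The chosen cut creates only C7, under control of the existing C8 centre, and splits the molecule into a bought arene and a three-carbon chiral-pool piece. The forward reaction must be a chelation-controlled addition that gives the threo alcohol and does not deprotonate C8.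

**7 to 6.** The carbon–magnesium bond is traced back to the aryl bromide 6 by direct metal insertion, a routine operation on a commercial arene.

**8 to 5.** The aldehyde 8 is taken back to the methyl ester 5 by an oxidation-level change at C7. The ester is configurationally robust and can be stored, whereas the aldehyde cannot. The forward reduction must stop at the aldehyde and must not erode C8.

**5 to 3 and 4.** The C8–O bond is cut at the ester stage, giving the α-hydroxy ester 3 and the phenol 4. Making the hindered ether here, by displacement at a carbon activated by the ester and with little steric hindrance, is far easier than at any later stage. The displacement inverts, so 3 must have the S configuration to give R in 5. The forward reaction must be a clean SN2 process without elimination toward C9.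

**3 to 2 to 1.** The silyl ether on the primary hydroxyl of 3 is removed to give methyl (S)-glycerate 2, which comes from the commercial acetonide ester 1 by acetal hydrolysis. The stereocentre of 1 supplies, after one inversion, the C8 centre of the target.

## Roads not taken

**Alternative 1:** The ether is cut between the C8 oxygen and the ring B carbon, with ring B carried as a cyclohexane-1,3-dione. Rh2(OAc)4 would turn 5-allyl-2-diazocyclohexane-1,3-dione A2 into a carbenoid that inserts into the free C8 hydroxyl of the silylene-protected triol A3, which is (4R,5R)-2,2-di-tert-butyl-4-(3,4,5-trimethoxyphenyl)-1,3,2-dioxasilinan-5-ol. The insertion gives the 2-alkoxy dione A1. Aromatisation of the dione ring, two O-methylations and removal of the silylene would follow.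
- Merits: the ether forms at a non-aromatic carbon, so the poor nucleophilicity of a di-ortho-substituted phenol is sidestepped. Both stereocentres of A3 are fixed beforehand by an asymmetric dihydroxylation (syn addition to an E-alkene gives threo), and no epimerisable carbonyl compound is handled.
- Weak points: A2 needs its own synthesis, and so does A3. Carbenoids from 2-diazo-1,3-diones such as A2 are prone to Wolff rearrangement and insert reluctantly into hindered secondary alcohols such as A3. The allyl alkene of A2 is itself a cyclopropanation partner. Dehydrogenating A1 to the aromatic level needs oxidants such as DDQ or I2, or Pd/C at high temperature, all of which threaten the allyl group and the benzylic silyl ether.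
- Comparison: the sequence is roughly twice as long. It is stronger in one respect, since the relative and absolute configuration of A3 rest on a dihydroxylation of well-established sense, whereas the chosen plan depends on a chelate to an aryl ether oxygen. The chosen plan sets against this an intact, purchased ring B, seven steps, and no oxidation in the presence of the allyl group.

**Alternative 2:** The C8–O bond to ring B and the C7–OH bond are cut together, leading to sinapyl alcohol A5 and phenol 4. A laccase (a multicopper oxidase, with O2) oxidises both phenols to radicals. The C8 radical of A5 couples with the phenoxyl oxygen of 4, and water adds to C7 of the quinone methide to give the diol A4. Methylation of the ring A phenol of A4 (MeI, K2CO3) would then give 10.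
- Merits: two steps, no protecting groups, water as solvent. On step economy nothing competes with it.
- Weak points: the radicals of A5 also couple with each other and the radical of 4 has its own pathways, so the cross-coupled ether is one component of a mixture. Water adds to the quinone methide with little facial bias, and for 2,6-dimethoxyphenyl ethers the addition tends to favour the erythro isomer, the opposite of what is needed. Laccase releases free radicals, and the dirigent proteins characterised so far steer 8–8' coupling, not an 8-O-4' cross-coupling, so A4 would be expected racemic.
- Comparison: if a protein were found that governs all three selectivities, this road would be clearly superior. As matters stand, the chosen plan gives up brevity and gains control of regiochemistry, relative and absolute configuration by known means.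

**Alternative 3:** No skeletal bond is cut at the key step. The C7–H bond is disconnected, leading to the racemic keto ester A7, which would come from the α-bromo keto ester A8 and the phenoxide of 4. RuCl(p-cymene)[(S,S)-TsDPEN] with HCO2H and Et3N reduces the ketone of A7 while C8 equilibrates through the enol, giving the hydroxy ester A6. Reduction of the ester of A6 with LiBH4 then gives 10.
- Merits: both stereocentres come from one catalytic step, the inputs A8 and 4 are racemic or achiral and cheap, no protecting group is needed, and the route is about four steps.
- Weak points: the syn/anti outcome of such dynamic kinetic reductions depends on the α-substituent, and for the bulky di-ortho-substituted aryloxy group of A7 the threo (2S,3R) isomer A6 is not assured. The electron-rich aryl ketone of A7 is a slow hydride acceptor. The Ru–H species generated from RuCl(p-cymene)[(S,S)-TsDPEN] in formic acid and triethylamine can move the allyl double bond into conjugation with ring B. A6 can undergo retro-aldol cleavage during the basic ester reduction.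
- Comparison: on step count and catalytic economy this road is better. The chosen plan sets against it a C8 centre of secure absolute configuration from the chiral pool, a C7 centre set by a simple substrate-controlled model that can be corrected through a ketone reduction if it fails, and an allyl group that never meets a transition-metal hydride.

Key step: step 6

Remark: C7, C8 and C9 denote the benzylic carbinol carbon, the ether-bearing carbon and the primary carbinol carbon of the propane chain. Compounds 1, 4 and 6 are taken as commercial. Aldehyde 8 is treated as configurationally labile and is not stored.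

## Route

Step 1
Reactants: 1 methyl (S)-2,2-dimethyl-1,3-dioxolane-4-carboxylate
Product: 2 methyl (S)-2,3-dihydroxypropanoate
Conditions: AcOH/H2O (4:1), 40 °C; concentrate with toluene below 35 °C
Reagents that add atoms: none
Why: Acid-catalysed acetal hydrolysis frees the 1,2-diol and releases acetone; the methyl ester survives dilute aqueous acetic acid at this temperature, the stereocentre is not involved, and evaporation avoids extracting the water-soluble diol.

Step 2
Reactants: 2 methyl (S)-2,3-dihydroxypropanoate
Product: 3 methyl (S)-2-hydroxy-3-[(triisopropylsilyl)oxy]propanoate
Conditions: TIPSCl (1.05 equiv), imidazole (2 equiv), DMF, 0 °C to rt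
Reagents that add atoms: chlorotriisopropylsilane (TIPSCl), CC(C)[Si](Cl)(C(C)C)C(C)C
Why: Silyl ether formation with a bulky chlorosilane; the reagent should discriminate between the primary hydroxyl and the secondary one, which is more hindered and deactivated by the adjacent ester, so silylation should occur at C3 only.

Step 3
Reactants: 3 methyl (S)-2-hydroxy-3-[(triisopropylsilyl)oxy]propanoate; 4 4-allyl-2,6-dimethoxyphenol
Product: 5 methyl (R)-2-(4-allyl-2,6-dimethoxyphenoxy)-3-[(triisopropylsilyl)oxy]propanoate
Conditions: PPh3 (1.5 equiv), DIAD (1.5 equiv), THF (concentrated), 0 °C to rt
Reagents that add atoms: none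
Why: Mitsunobu etherification; the phenol is acidic enough to protonate the betaine and its phenoxide displaces the alkoxyphosphonium group in an SN2 process that the adjacent ester accelerates and keeps free of ionisation, so C2 should invert cleanly from S to R, and the hindered ether is made at the least hindered stage of the chain.

Step 4
Reactants: 6 5-bromo-1,2,3-trimethoxybenzene
Product: 7 (3,4,5-trimethoxyphenyl)magnesium bromide
Conditions: Mg turnings (1.2 equiv), cat. I2, THF, 40–50 °C; used as a titrated solution
Reagents that add atoms: magnesium, [Mg]
Why: Grignard formation by direct insertion of magnesium into an aryl bromide; the methoxy groups are inert and the reagent is a known, stable arylmagnesium halide.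

Step 5
Reactants: 5 methyl (R)-2-(4-allyl-2,6-dimethoxyphenoxy)-3-[(triisopropylsilyl)oxy]propanoate
Product: 8 (R)-2-(4-allyl-2,6-dimethoxyphenoxy)-3-[(triisopropylsilyl)oxy]propanal
Conditions: iBu2AlH (1.1 equiv), CH2Cl2, −78 °C; aq. potassium sodium tartrate (KNaC4H4O6), cold; dried and used at once
Reagents that add atoms: none
Why: Partial reduction of an ester with iBu2AlH at low temperature; the tetrahedral aluminium hemiacetal is stabilised by the α-aryloxy oxygen and collapses to the aldehyde only on work-up, which holds back over-reduction, while the cold near-neutral work-up and immediate use protect the C8 centre.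

Step 6
Reactants: 8 (R)-2-(4-allyl-2,6-dimethoxyphenoxy)-3-[(triisopropylsilyl)oxy]propanal; 7 (3,4,5-trimethoxyphenyl)magnesium bromide
Product: 9 (1R,2R)-2-(4-allyl-2,6-dimethoxyphenoxy)-1-(3,4,5-trimethoxyphenyl)-3-[(triisopropylsilyl)oxy]propan-1-ol
Conditions: 8, MgBr2·OEt2 (1.5 equiv), CH2Cl2, −78 °C, 20 min; then 7 (2 equiv, in THF) dropwise, −78 to −40 °C; sat. aq. NH4Cl
Reagents that add atoms: none
Why: This is a nucleophilic 1,2-addition of an arylmagnesium halide to an aldehyde under Cram chelate control; the closest known type is the chelation-controlled addition of Grignard reagents to α-alkoxy aldehydes, which gives syn (threo) 1,2-diol monoethers. Precomplexation with MgBr2·OEt2 in a non-coordinating solvent lets magnesium bind the carbonyl oxygen and the C8 ether oxygen in a five-membered chelate, with an ortho-methoxy oxygen of ring B available as a third donor. In this chelate the carbonyl group and the C8–O bond are held syn-periplanar, so the two faces of the aldehyde differ by the C8 hydrogen on one side and the CH2OSi(iPr)3 arm on the other. The aryl group of 7 should be delivered from the hydrogen side, which forms the bond from ring A to C7 and sets C7 as R, threo to the R centre at C8. No ring is closed; one skeletal bond and one stereocentre are formed. The step needs diastereofacial selectivity only, since absolute configuration is inherited from C8. That selectivity is secured by three things: the donor ability of the twisted di-ortho-substituted aryl ether oxygen, the bulky triisopropylsilyl group that keeps the C9 oxygen out of a competing six-membered chelate, and the low temperature with a weakly basic aryl nucleophile, which leaves the C8 hydrogen untouched.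

Step 7
Reactants: 9 (1R,2R)-2-(4-allyl-2,6-dimethoxyphenoxy)-1-(3,4,5-trimethoxyphenyl)-3-[(triisopropylsilyl)oxy]propan-1-ol
Product: 10 (1R,2R)-2-(4-allyl-2,6-dimethoxyphenoxy)-1-(3,4,5-trimethoxyphenyl)propane-1,3-diol
Conditions: Bu4NF (1.2 equiv), THF, 0 °C to rt
Reagents that add atoms: none
Why: Fluoride-induced cleavage of a silyl ether, driven by Si–F bond formation; the conditions are not acidic, so the ionisable benzylic alcohol, the aryl ethers and the allyl group should be untouched, and neither stereocentre takes part.

## Compound list

1 | methyl (S)-2,2-dimethyl-1,3-dioxolane-4-carboxylate | COC(=O)[C@@H]1COC(C)(C)O1 | starting material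
2 | methyl (S)-2,3-dihydroxypropanoate (methyl L-glycerate) | COC(=O)[C@@H](O)CO | intermediate
3 | methyl (S)-2-hydroxy-3-[(triisopropylsilyl)oxy]propanoate | COC(=O)[C@@H](O)CO[Si](C(C)C)(C(C)C)C(C)C | intermediate
4 | 4-allyl-2,6-dimethoxyphenol | C=CCc1cc(OC)c(O)c(OC)c1 | starting material
5 | methyl (R)-2-(4-allyl-2,6-dimethoxyphenoxy)-3-[(triisopropylsilyl)oxy]propanoate | C=CCc1cc(OC)c(O[C@H](CO[Si](C(C)C)(C(C)C)C(C)C)C(=O)OC)c(OC)c1 | intermediate
6 | 5-bromo-1,2,3-trimethoxybenzene | COc1cc(Br)cc(OC)c1OC | starting material
7 | (3,4,5-trimethoxyphenyl)magnesium bromide | COc1cc([Mg]Br)cc(OC)c1OC | intermediate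
8 | (R)-2-(4-allyl-2,6-dimethoxyphenoxy)-3-[(triisopropylsilyl)oxy]propanal | C=CCc1cc(OC)c(O[C@H](CO[Si](C(C)C)(C(C)C)C(C)C)C=O)c(OC)c1 | intermediate
9 | (1R,2R)-2-(4-allyl-2,6-dimethoxyphenoxy)-1-(3,4,5-trimethoxyphenyl)-3-[(triisopropylsilyl)oxy]propan-1-ol | C=CCc1cc(OC)c(O[C@H](CO[Si](C(C)C)(C(C)C)C(C)C)[C@H](O)c2cc(OC)c(OC)c(OC)c2)c(OC)c1 | intermediate
10 | (1R,2R)-2-(4-allyl-2,6-dimethoxyphenoxy)-1-(3,4,5-trimethoxyphenyl)propane-1,3-diol | C=CCc1cc(OC)c(O[C@H](CO)[C@H](O)c2cc(OC)c(OC)c(OC)c2)c(OC)c1 | target

## Step count and risks

Total step count: 7. Longest linear sequence: 6 steps (steps 1, 2, 3, 5, 6 and 7, from 1 to 10). Step 4 is a one-step side branch.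

**Step 6 (key step).** The most likely failure is insufficient facial selectivity. If magnesium does not hold the hindered aryl ether oxygen firmly, the open-chain polar Felkin–Anh pathway competes and delivers the aryl group to the other face. Partial epimerisation at C8 by the basic reagent would lower the optical purity as well. The fallback sets out from ester 5 and returns at 9. Ester 5 would be converted with MeNH(OMe)·HCl and i-PrMgCl (THF, −20 °C) into (R)-2-(4-allyl-2,6-dimethoxyphenoxy)-N-methoxy-N-methyl-3-[(triisopropylsilyl)oxy]propanamide F1. Addition of Grignard reagent 7 to this amide at low temperature would give (R)-2-(4-allyl-2,6-dimethoxyphenoxy)-1-(3,4,5-trimethoxyphenyl)-3-[(triisopropylsilyl)oxy]propan-1-one F2. Reduction of the ketone with the bulky, poorly chelating hydride KBH(s-Bu)3 (THF, −78 °C) should follow the Felkin–Anh model, with hydride arriving anti to the C8–O bond, and lead to the same threo alcohol 9. The stereochemical problem is thus turned from a chelate-controlled aryl addition into a non-chelate hydride addition.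

**Step 3.** Etherification may be slow because the phenol is flanked by two methoxy groups. The activated alcohol could then eliminate toward C3, or be captured by the reduced azodicarboxylate. The fallback sets out from 3 and returns at 5. Alcohol 3 would be converted (Tf2O, 2,6-lutidine, CH2Cl2, −78 °C) into methyl (S)-3-[(triisopropylsilyl)oxy]-2-{[(trifluoromethyl)sulfonyl]oxy}propanoate F3. The triflate would be displaced by the potassium phenoxide of 4 (K2CO3, MeCN, −20 °C to rt) in an SN2 reaction with inversion, which gives 5.

**Step 5.** Over-reduction to the primary alcohol and epimerisation of the α-aryloxy aldehyde during work-up are the likely losses. The fallback sets out from 5 and returns at 8. Full reduction with LiBH4 (THF, 0 °C) would give (S)-2-(4-allyl-2,6-dimethoxyphenoxy)-3-[(triisopropylsilyl)oxy]propan-1-ol F4. Oxidation with Dess–Martin periodinane buffered with NaHCO3 (CH2Cl2, 0 °C) would then give the aldehyde 8 under non-basic conditions.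

**Step 4.** Sluggish initiation and reductive homocoupling of the electron-rich aryl bromide could lower the titre of the reagent. The fallback sets out from 6 and returns at 7. Bromine–lithium exchange with n-BuLi (THF, −78 °C) would give (3,4,5-trimethoxyphenyl)lithium F5, and transmetalation with MgBr2·OEt2 would give the same arylmagnesium bromide 7.

## Further compounds

F1 | step 6 | (R)-2-(4-allyl-2,6-dimethoxyphenoxy)-N-methoxy-N-methyl-3-[(triisopropylsilyl)oxy]propanamide | C=CCc1cc(OC)c(O[C@H](CO[Si](C(C)C)(C(C)C)C(C)C)C(=O)N(C)OC)c(OC)c1
F2 | step 6 | (R)-2-(4-allyl-2,6-dimethoxyphenoxy)-1-(3,4,5-trimethoxyphenyl)-3-[(triisopropylsilyl)oxy]propan-1-one | C=CCc1cc(OC)c(O[C@H](CO[Si](C(C)C)(C(C)C)C(C)C)C(=O)c2cc(OC)c(OC)c(OC)c2)c(OC)c1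
F3 | step 3 | methyl (S)-3-[(triisopropylsilyl)oxy]-2-{[(trifluoromethyl)sulfonyl]oxy}propanoate | COC(=O)[C@@H](OS(=O)(=O)C(F)(F)F)CO[Si](C(C)C)(C(C)C)C(C)C
F4 | step 5 | (S)-2-(4-allyl-2,6-dimethoxyphenoxy)-3-[(triisopropylsilyl)oxy]propan-1-ol | C=CCc1cc(OC)c(O[C@H](CO[Si](C(C)C)(C(C)C)C(C)C)CO)c(OC)c1
F5 | step 4 | (3,4,5-trimethoxyphenyl)lithium | [Li]c1cc(OC)c(OC)c(OC)c1
A1 | alternative 1 | 5-allyl-2-{[(4R,5R)-2,2-di-tert-butyl-4-(3,4,5-trimethoxyphenyl)-1,3,2-dioxasilinan-5-yl]oxy}cyclohexane-1,3-dione (dione ring centres unspecified) | C=CCC1CC(=O)C(O[C@@H]2CO[Si](C(C)(C)C)(C(C)(C)C)O[C@@H]2c3cc(OC)c(OC)c(OC)c3)C(=O)C1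
A2 | alternative 1 | 5-allyl-2-diazocyclohexane-1,3-dione | C=CCC1CC(=O)C(=[N+]=[N-])C(=O)C1
A3 | alternative 1 | (4R,5R)-2,2-di-tert-butyl-4-(3,4,5-trimethoxyphenyl)-1,3,2-dioxasilinan-5-ol | O[C@@H]1CO[Si](C(C)(C)C)(C(C)(C)C)O[C@@H]1c1cc(OC)c(OC)c(OC)c1
A4 | alternative 2 | (1R,2R)-2-(4-allyl-2,6-dimethoxyphenoxy)-1-(4-hydroxy-3,5-dimethoxyphenyl)propane-1,3-diol | C=CCc1cc(OC)c(O[C@H](CO)[C@H](O)c2cc(OC)c(O)c(OC)c2)c(OC)c1
A5 | alternative 2 | (E)-sinapyl alcohol, 4-[(E)-3-hydroxyprop-1-en-1-yl]-2,6-dimethoxyphenol | COc1cc(/C=C/CO)cc(OC)c1O
A6 | alternative 3 | ethyl (2S,3R)-2-(4-allyl-2,6-dimethoxyphenoxy)-3-hydroxy-3-(3,4,5-trimethoxyphenyl)propanoate | C=CCc1cc(OC)c(O[C@H](C(=O)OCC)[C@H](O)c2cc(OC)c(OC)c(OC)c2)c(OC)c1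
A7 | alternative 3 | ethyl 2-(4-allyl-2,6-dimethoxyphenoxy)-3-oxo-3-(3,4,5-trimethoxyphenyl)propanoate (racemic) | C=CCc1cc(OC)c(OC(C(=O)OCC)C(=O)c2cc(OC)c(OC)c(OC)c2)c(OC)c1
A8 | alternative 3 | ethyl 2-bromo-3-oxo-3-(3,4,5-trimethoxyphenyl)propanoate (racemic) | CCOC(=O)C(Br)C(=O)c1cc(OC)c(OC)c(OC)c1
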